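## Structural features

The target is a flavanone: a benzopyranone (rings A and C fused) that carries ring B on C2 through a C–C bond. Ring A is a phloroglucinol nucleus with free hydroxyls on C5 and C7, a prenyl group on C6 between them, and its third oxygen built into ring C as O1. Ring B is a 4-hydroxyphenyl unit with an (E)-geranyl chain on C3', ortho to the hydroxyl. C2 is the only stereocentre (S). It is benzylic, it is the oxygen-bearing end of a β-aryloxy ketone, and it lies para to the ring B oxygen, so it can be lost by retro-oxa-Michael opening to the chalcone or by ionisation. The three trisubstituted alkenes sit next to phenols and cyclise to chromans in strong acid; they also rule out hydrogenolysis, peracids, osmium reagents and electrophilic halogen. The real difficulties are placing the prenyl group on C6 and not C8 (the two ortho oxygens of a nearly symmetric ring A must be told apart) and fixing C2 in a step that cannot scramble it. The key step uses two facts: O1–C2 is an aryl alkyl ether bond at the stereocentre, and C2 and C4 are 1,3-related oxygenated carbons. A dithiane at C4 and a C2–C3 oxirane therefore deliver the chain with C2 already configured, and the C8a phenol closes ring C on C2 by SN2 inversion.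

## Logic of the disconnections

24 to 23: the three phenolic O–H bonds are traced back to O–CH2OCH3 acetals. The phenols must be silent during the organolithium and Mitsunobu chemistry, and the acetals on ring A also steer lithiation. The gain is one global final step. The demand is a solvolysis mild enough for the isoprenyl alkenes and for C2.

23 to 22: the C4 carbonyl is traced back to a dithioketal (two C–S bonds). No ketone may exist while C2 carries a leaving group, and the same sulfur ring is the acyl anion carrier of the fragment union. The demand is an unmasking that leaves three alkenes alone, so S-alkylation and hydrolysis are chosen over oxidants or mercury salts.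

22 to 21: the O1–C2 bond is cut. This opens ring C and leaves a phenol and a secondary benzylic alcohol of opposite configuration (1R). The gain is an acyclic precursor whose only stereocentre is a carbinol. The demand is a clean SN2 closure at an electron-rich benzylic carbon, by the one free phenol only.

21 to 9 plus 19 (through 20): the C3–C4 bond is cut. C4 becomes a dithiane carbanion and C3 the terminal carbon of an oxirane, which matches the 1,3-dioxygenation and joins the two aryl halves convergently without touching C2. The phenol is carried as its lithium salt, so no extra protecting group orthogonal to three acetals is needed. The demands are attack at the terminal carbon only and S configuration in 19.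

9 to 8 to 7: the two C–S bonds, then the C4–C4a bond, are cut. 7 has a mirror plane through its hydroxyl and prenyl carbons, so its two free ring positions are equivalent. One ortho formylation therefore fixes the prenyl group on C6 and the free hydroxyl on C8a together. The demands are ortho selectivity and a thioacetalisation that spares the acetals.

7 to 6 to 3 plus 4 (through 5), then 3 to 2 to 1: the aryl–prenyl bond, the O–Si bond and the O–CH2 bonds are cut. The silyl ether marks the oxygen that becomes O1; being bulky and non-coordinating, it leaves the carbon between the two acetals as the only lithiation site. The demand is mono-silylation of a symmetric triol, handled statistically with excess 1.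

19 to 17 (through 18): the oxirane C–O bond and the C2–H bond are cut. A catalyst-controlled ketone reduction sets C2 without a resolution and without an oxidant that would have to choose between a styrene and the geranyl alkenes. The demand is a reduction that touches only C=O.

17 to 14 plus 15 (through 16), 14 to 11 plus 12 (through 13), 11 to 10: the aryl–acyl bond, the aryl–geranyl bond and the O–CH2 bond are cut. The two bromines of 10 are the two handles: the one ortho to the acetal exchanges first, the para one second. The demands are clean regioselection in the first exchange and SN2 (not SN2') allylation with the E geometry kept.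

## Other disconnections considered

Alternative 1: Ring A is taken apart instead of ring C. The cuts are C8–C8a, C5–C6, C7–C8 and C4a–C5, leading to the enantioenriched 6-diazoacetyl-2-aryl-2,3-dihydropyran-4-one A2 and the prenyl-bearing siloxyalkyne A3. Forward, irradiation of A2 would trigger a Wolff rearrangement to a vinylketene, which should add A3 in a [2+2] sense. A 4π opening of the cyclobutenone and a 6π closure of the dienylketene would then give phenol A1 (Danheiser benzannulation).
- In favour: the pattern 5-OH / 6-prenyl / 7-silyloxy / 8-H follows from the mechanism, so the C6-versus-C8 question never arises and the 5-OH is born free. On ring A regiocontrol this plan is the better one, since the chosen route needs a silyl marker and a symmetric intermediate for the same result.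
- Also in favour: C2 is not a reaction centre in the key step, and the silyl ethers of A1 could be removed with buffered fluoride, which is gentler on the isoprenyl chains than the acid of step 14.
- Against: A2 must be made with C2 already set (for example by an enantioselective hetero-Diels–Alder reaction of the ring B aldehyde) and then equipped with the diazo ketone; A3 needs its own synthesis. Both are sensitive.
- Against: the thermal stages expose a β-aryloxy enone to heat, where retro-oxa-Michael opening can erode C2, and ketene or carbene intermediates may stray onto the geranyl alkenes.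
- Comparison: a four-bond cascade has more ways to fail than a single SN2 closure, and two multi-step fragments before the key step should make it longer.

Alternative 2: The cut is C4–C4a, leading to the (S)-3-aryl-3-aryloxypropanoic acid A5, whose aryloxy part is the symmetric phenol 7 of the chosen route. Forward, activation of the acid (mixed anhydride with trifluoroacetic anhydride, or acid chloride with a mild Lewis acid) would acylate one of two equivalent ortho positions and give flavanone A4.
- In favour: regiochemistry is automatic for the same symmetry reason as in step 5. No dithiane, no unmasking and no organolithium coupling are needed, so on step economy this alternative is the better one.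
- Also in favour: the acetate on ring B lowers both the nucleophilicity of ring B and the tendency of C2 to ionise, a refinement the MOM-protected ring B of the chosen route lacks.
- Against: the O1–C2 bond of A5 must itself be made stereospecifically, most plausibly by an intermolecular Mitsunobu reaction of 7 with an (R)-β-hydroxy ester. That faces the same ionisation problem without the help of intramolecularity.
- Against: Friedel–Crafts activation is acidic and electrophilic. It threatens the MOM ethers and the three alkenes, and β-elimination of the phenoxide from the activated acid would destroy the stereocentre and the ether bond.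
- Comparison: equal on ring A regiocontrol, better on length, clearly worse on functional-group compatibility of the key step and on protection of C2. In the chosen plan C2 is formed last, under neutral conditions, with C4 masked.

Alternative 3: The cut is O1–C8a: the aryl–oxygen bond is made instead of the alkyl–oxygen bond, from bromo diol A7 in which the (S)-benzylic hydroxyl is already in place. Forward, CuI (copper iodide, monovalent copper) with a phenanthroline ligand and Cs2CO3 would couple the C2 alkoxide with the ortho bromide (Ullmann-type etherification) to flavan-4-ol A6. Retention is expected because no bond to C2 is broken. Oxidation at C4 and MOM removal would finish.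
- In favour: the stereocentre is never an electrophile, so the ionisation problem of the Mitsunobu closure does not exist. On stereochemical security of the ring closure this alternative is the better one.
- Also in favour: closure through the C4 hydroxyl would need a four-membered ring, so the two alcohols do not compete, and no sulfur is involved.
- Against: ring A must carry bromine on C8a beside three oxygen substituents and a prenyl group. That removes the symmetry that makes regiocontrol trivial in the chosen route and collides with organolithium-based prenylation.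
- Against: the aryl bromide is electron-rich and ortho-substituted, the worst case for copper-mediated C–O coupling. At the temperature needed a secondary benzylic alkoxide can be oxidised, the bromide reduced, and the doubly activated C4 carbinol dehydrated.
- Comparison: better on configurational safety, equal on convergence (a C3–C4 bond joins two aryl halves in both), weaker on ring A regiocontrol and on reliability of the key coupling, and one to two steps longer because of the redox adjustment at C4.

Key step: step 12

Assumption: 10 and 15 are taken as commercial, and organolithium species generated in a separate operation are numbered as non-isolated intermediates; CIP analysis confirms 21 as 1R and 22 as 2S, so oxirane 19 must be S (its descriptor differs from that of 21 only because ring opening changes the substituent ranks).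

## Route

Step 1
Reactants: 1 phloroglucinol (benzene-1,3,5-triol)
Product: 2 5-(triisopropylsilyloxy)benzene-1,3-diol
Conditions: TIPSCl (1.0 equiv), imidazole, 1 (3 equiv), DMF, 0 °C → rt
Reagents that add atoms: triisopropylsilyl chloride (TIPSCl), CC(C)[Si](Cl)(C(C)C)C(C)C
Why: Statistical mono-silylation of a threefold-symmetric triol; the excess of cheap 1 suppresses bis-silylation and is washed out with water.

Step 2
Reactants: 2 5-(triisopropylsilyloxy)benzene-1,3-diol
Product: 3 triisopropyl[3,5-bis(methoxymethoxy)phenoxy]silane
Conditions: MOMCl (2.5 equiv), i-Pr2NEt, CH2Cl2, 0 °C → rt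
Reagents that add atoms: chloromethyl methyl ether (MOMCl), COCCl
Why: O-alkylation of both phenols to MOM ethers under amine base, which leaves the aryl silyl ether intact.

Step 3
Reactants: 3 triisopropyl[3,5-bis(methoxymethoxy)phenoxy]silane; 4 prenyl bromide (1-bromo-3-methylbut-2-ene)
Product: 6 triisopropyl[3,5-bis(methoxymethoxy)-4-(3-methylbut-2-en-1-yl)phenoxy]silane, via aryllithium 5 (not isolated)
Conditions: n-BuLi (1.1 equiv), TMEDA, THF, 0 °C; CuBr·SMe2 (10 mol%), 4, −78 → 0 °C
Reagents that add atoms: none
Why: Directed ortho-metalation: the carbon flanked by two MOM ethers is lithiated cooperatively while the bulky, non-coordinating silyl ether shields its own neighbours; copper-catalysed allylation of 5 at the primary carbon of 4 (SN2) gives the linear prenyl group.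

Step 4
Reactants: 6 triisopropyl[3,5-bis(methoxymethoxy)-4-(3-methylbut-2-en-1-yl)phenoxy]silane
Product: 7 3,5-bis(methoxymethoxy)-4-(3-methylbut-2-en-1-yl)phenol
Conditions: Bu4NF, THF, 0 °C → rt; NH4Cl (aq)
Reagents that add atoms: none
Why: Fluoride desilylation of an aryl silyl ether; MOM ethers and the alkene are inert, and the product is the mirror-symmetric monophenol.

Step 5
Reactants: 7 3,5-bis(methoxymethoxy)-4-(3-methylbut-2-en-1-yl)phenol
Product: 8 6-hydroxy-2,4-bis(methoxymethoxy)-3-(3-methylbut-2-en-1-yl)benzaldehyde (CHO flanked by OH and OMOM; prenyl between the two OMOM groups)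
Conditions: MgCl2 (2 equiv), Et3N (4 equiv), (CH2O)n, MeCN, reflux
Reagents that add atoms: paraformaldehyde (formaldehyde), C=O
Why: Casnati–Skattebøl formylation: the magnesium phenoxide delivers formaldehyde to the ortho carbon only, and the two ortho carbons of 7 are equivalent, so one aldehyde forms with prenyl para to the free hydroxyl; basic conditions spare the MOM ethers.

Step 6
Reactants: 8 6-hydroxy-2,4-bis(methoxymethoxy)-3-(3-methylbut-2-en-1-yl)benzaldehyde
Product: 9 2-(1,3-dithian-2-yl)-3,5-bis(methoxymethoxy)-4-(3-methylbut-2-en-1-yl)phenol
Conditions: HS(CH2)3SH (1.05 equiv), BF3·OEt2 (0.3 equiv), CH2Cl2, −20 → 0 °C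
Reagents that add atoms: propane-1,3-dithiol, SCCCS
Why: Lewis-acid-catalysed dithioacetalisation; catalytic acid, low temperature and only a slight excess of dithiol leave no thiol to drive MOM cleavage, and the free hydroxyl is para to the prenyl group, so no chroman can form.

Step 7
Reactants: 10 2,4-dibromophenol
Product: 11 2,4-dibromo-1-(methoxymethoxy)benzene
Conditions: MOMCl, i-Pr2NEt, CH2Cl2, 0 °C → rt
Reagents that add atoms: chloromethyl methyl ether (MOMCl), COCCl
Why: MOM ether formation; the acetal protects the phenol and will direct the first bromine–lithium exchange.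

Step 8
Reactants: 11 2,4-dibromo-1-(methoxymethoxy)benzene; 12 geranyl bromide ((2E)-1-bromo-3,7-dimethylocta-2,6-diene)
Product: 14 4-bromo-2-[(2E)-3,7-dimethylocta-2,6-dien-1-yl]-1-(methoxymethoxy)benzene, via aryllithium 13 (not isolated)
Conditions: n-BuLi (1.0 equiv), THF, −78 °C; CuBr·SMe2 (10 mol%), 12, −78 → 0 °C
Reagents that add atoms: none
Why: Bromine–lithium exchange is fastest at the bromine ortho to the coordinating, inductively activating MOM ether, giving chelated 13 and keeping the para bromine as the second handle; copper-catalysed SN2 allylation with 12 keeps the E geometry because the fully substituted γ-carbon disfavours SN2' attack.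

Step 9
Reactants: 14 4-bromo-2-[(2E)-3,7-dimethylocta-2,6-dien-1-yl]-1-(methoxymethoxy)benzene; 15 2-chloro-N-methoxy-N-methylacetamide
Product: 17 2-chloro-1-{3-[(2E)-3,7-dimethylocta-2,6-dien-1-yl]-4-(methoxymethoxy)phenyl}ethanone, via aryllithium 16 (not isolated)
Conditions: n-BuLi (1.05 equiv), THF, −78 °C; 15, −78 → −40 °C; NH4Cl (aq)
Reagents that add atoms: none
Why: Bromine–lithium exchange followed by Weinreb ketone synthesis; the chelated tetrahedral adduct survives until the quench, so no over-addition occurs and the α-chloride is kept.

Step 10
Reactants: 17 2-chloro-1-{3-[(2E)-3,7-dimethylocta-2,6-dien-1-yl]-4-(methoxymethoxy)phenyl}ethanone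
Product: 19 (2S)-2-{3-[(2E)-3,7-dimethylocta-2,6-dien-1-yl]-4-(methoxymethoxy)phenyl}oxirane, via chlorohydrin 18 (not isolated)
Conditions: RuCl(p-cymene)[(R,R)-TsDPEN] (1 mol%), HCO2H–Et3N (5:2), EtOAc, rt; then NaOH (aq, excess), 0 °C → rt
Reagents that add atoms: none
Why: Noyori asymmetric transfer hydrogenation reduces only the ketone (isolated alkenes are inert to the ruthenium hydride); the (R,R) catalyst attacks the face that gives (R)-1-phenylethanol from acetophenone, which here is the 1S chlorohydrin 18 because CH2Cl outranks aryl; hydroxide then closes the oxirane by intramolecular Williamson displacement at the primary carbon, so the stereocentre is untouched and 19 is S.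

Step 11
Reactants: 9 2-(1,3-dithian-2-yl)-3,5-bis(methoxymethoxy)-4-(3-methylbut-2-en-1-yl)phenol; 19 (2S)-2-{3-[(2E)-3,7-dimethylocta-2,6-dien-1-yl]-4-(methoxymethoxy)phenyl}oxirane
Product: 21 (1R)-1-{3-[(2E)-3,7-dimethylocta-2,6-dien-1-yl]-4-(methoxymethoxy)phenyl}-2-{2-[2-hydroxy-4,6-bis(methoxymethoxy)-5-(3-methylbut-2-en-1-yl)phenyl]-1,3-dithian-2-yl}ethanol, via dilithio species 20 (not isolated)
Conditions: 9 (1.15 equiv), n-BuLi (2.0 equiv per 9), THF, −78 → 0 °C; then 19, DMPU, −78 → 0 °C; NH4Cl (aq)
Reagents that add atoms: none
Why: Corey–Seebach alkylation: the second equivalent of base lithiates the dithiane carbon of the lithium phenoxide, and the soft, hindered carbanion of 20 opens the oxirane at its unhindered terminal carbon (SN2), so the benzylic C–O bond keeps its configuration; the descriptor changes from S to R only through the change in substituent ranks.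

Step 12
Reactants: 21 (1R)-1-{3-[(2E)-3,7-dimethylocta-2,6-dien-1-yl]-4-(methoxymethoxy)phenyl}-2-{2-[2-hydroxy-4,6-bis(methoxymethoxy)-5-(3-methylbut-2-en-1-yl)phenyl]-1,3-dithian-2-yl}ethanol
Product: 22 (2S)-5,7,4'-tris(methoxymethoxy)-6-prenyl-3'-geranylflavan-4-one propane-1,3-diyl dithioketal (spiro[chromane-4,2'-[1,3]dithiane])
Conditions: PPh3 (1.5 equiv), DIAD (1.5 equiv, slow addition), toluene (0.02 M), −20 → 0 °C
Reagents that add atoms: none
Why: Mitsunobu etherification: PPh3 and DIAD form a betaine that deprotonates the C8a phenol (the only acidic OH) and turns the C2 hydroxyl of 21 into an alkoxyphosphonium leaving group, which the phenoxide displaces from the face opposite to the departing Ph3P=O. The closest known reaction type is the intramolecular Mitsunobu cyclisation of 2-(3-aryl-3-hydroxypropyl)phenols to 2-arylchromans with inversion. Ring C closes in a 6-exo-tet mode (O1 attacks C2, leaving group outside the ring). The new stereocentre is substrate-controlled: the 1R carbinol carbon, set by the catalyst in step 10 and carried unchanged through step 11, is inverted to 2S. The step needs SN2 substitution to beat ionisation to the para-alkoxybenzylic cation and E2 loss of a C3 hydrogen; the intramolecular nucleophile, the gem-disubstituted dithiane carbon next to C3 (Thorpe–Ingold compression), toluene as a non-ionising solvent and low temperature favour substitution. Chemoselectivity and regiochemistry are secured because the C5, C7 and C4' oxygens are MOM ethers, so only the C8a oxygen can close and the prenyl group must end on C6. With C4 as a dithioketal there is no carbonyl, hence no enolisation, no chalcone formation and no retro-oxa-Michael path to racemise C2 after closure.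

Step 13
Reactants: 22 (2S)-5,7,4'-tris(methoxymethoxy)-6-prenyl-3'-geranylflavan-4-one propane-1,3-diyl dithioketal
Product: 23 (2S)-5,7,4'-tris(methoxymethoxy)-6-prenyl-3'-geranylflavanone
Conditions: MeI (10 equiv), CaCO3, MeCN–H2O (4:1), 45 °C
Reagents that add atoms: water, O
Why: Alkylative dithioketal hydrolysis: S-methylation gives a sulfonium ion that opens to an aryl-stabilised thionium ion and is trapped by water; MeI does not react with alkenes, acetals or the ether at C2, and CaCO3 keeps the medium near neutral.

Step 14
Reactants: 23 (2S)-5,7,4'-tris(methoxymethoxy)-6-prenyl-3'-geranylflavanone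
Product: 24 (2S)-5,7,4'-trihydroxy-6-prenyl-3'-geranylflavanone
Conditions: HCl (3 M aq), MeOH, 40 °C
Reagents that add atoms: none
Why: Acid-catalysed acetal exchange with methanol removes the three MOM ethers (the one on C5 fastest, assisted by the neighbouring carbonyl); mild temperature and short exposure are meant to keep alkene protonation and ring opening at C2 behind acetal cleavage.

## Compound list

1 | phloroglucinol (benzene-1,3,5-triol) | Oc1cc(O)cc(O)c1 | starting material
2 | 5-(triisopropylsilyloxy)benzene-1,3-diol | CC(C)[Si](Oc1cc(O)cc(O)c1)(C(C)C)C(C)C | intermediate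
3 | triisopropyl[3,5-bis(methoxymethoxy)phenoxy]silane | COCOc1cc(OCOC)cc(O[Si](C(C)C)(C(C)C)C(C)C)c1 | intermediate
4 | prenyl bromide (1-bromo-3-methylbut-2-ene) | CC(C)=CCBr | starting material
5 | [2,6-bis(methoxymethoxy)-4-(triisopropylsilyloxy)phenyl]lithium (formed in the flask) | [Li]c1c(OCOC)cc(O[Si](C(C)C)(C(C)C)C(C)C)cc1OCOC | intermediate
6 | triisopropyl[3,5-bis(methoxymethoxy)-4-(3-methylbut-2-en-1-yl)phenoxy]silane | CC(C)=CCc1c(OCOC)cc(O[Si](C(C)C)(C(C)C)C(C)C)cc1OCOC | intermediate
7 | 3,5-bis(methoxymethoxy)-4-(3-methylbut-2-en-1-yl)phenol | CC(C)=CCc1c(OCOC)cc(O)cc1OCOC | intermediate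
8 | 6-hydroxy-2,4-bis(methoxymethoxy)-3-(3-methylbut-2-en-1-yl)benzaldehyde | O=Cc1c(O)cc(OCOC)c(CC=C(C)C)c1OCOC | intermediate
9 | 2-(1,3-dithian-2-yl)-3,5-bis(methoxymethoxy)-4-(3-methylbut-2-en-1-yl)phenol | Oc1cc(OCOC)c(CC=C(C)C)c(OCOC)c1C1SCCCS1 | intermediate
10 | 2,4-dibromophenol | Oc1ccc(Br)cc1Br | starting material
11 | 2,4-dibromo-1-(methoxymethoxy)benzene | COCOc1ccc(Br)cc1Br | intermediate
12 | geranyl bromide ((2E)-1-bromo-3,7-dimethylocta-2,6-diene) | CC(C)=CCC/C(C)=C/CBr | starting material
13 | [5-bromo-2-(methoxymethoxy)phenyl]lithium (formed in the flask) | COCOc1ccc(Br)cc1[Li] | intermediate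
14 | 4-bromo-2-[(2E)-3,7-dimethylocta-2,6-dien-1-yl]-1-(methoxymethoxy)benzene | CC(C)=CCC/C(C)=C/Cc1cc(Br)ccc1OCOC | intermediate
15 | 2-chloro-N-methoxy-N-methylacetamide | CON(C)C(=O)CCl | starting material
16 | {3-[(2E)-3,7-dimethylocta-2,6-dien-1-yl]-4-(methoxymethoxy)phenyl}lithium (formed in the flask) | CC(C)=CCC/C(C)=C/Cc1cc([Li])ccc1OCOC | intermediate
17 | 2-chloro-1-{3-[(2E)-3,7-dimethylocta-2,6-dien-1-yl]-4-(methoxymethoxy)phenyl}ethanone | CC(C)=CCC/C(C)=C/Cc1cc(C(=O)CCl)ccc1OCOC | intermediate
18 | (1S)-2-chloro-1-{3-[(2E)-3,7-dimethylocta-2,6-dien-1-yl]-4-(methoxymethoxy)phenyl}ethanol (formed in the flask) | CC(C)=CCC/C(C)=C/Cc1cc([C@H](O)CCl)ccc1OCOC | intermediate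
19 | (2S)-2-{3-[(2E)-3,7-dimethylocta-2,6-dien-1-yl]-4-(methoxymethoxy)phenyl}oxirane | CC(C)=CCC/C(C)=C/Cc1cc([C@H]2CO2)ccc1OCOC | intermediate
20 | dilithio derivative of 9: lithium phenoxide with 2-lithio-1,3-dithiane (formed in the flask) | [Li]Oc1cc(OCOC)c(CC=C(C)C)c(OCOC)c1C1([Li])SCCCS1 | intermediate
21 | (1R)-1-{3-[(2E)-3,7-dimethylocta-2,6-dien-1-yl]-4-(methoxymethoxy)phenyl}-2-{2-[2-hydroxy-4,6-bis(methoxymethoxy)-5-(3-methylbut-2-en-1-yl)phenyl]-1,3-dithian-2-yl}ethanol | CC(C)=CCC/C(C)=C/Cc1cc([C@H](O)CC4(SCCCS4)c2c(O)cc(OCOC)c(CC=C(C)C)c2OCOC)ccc1OCOC | intermediate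
22 | (2S)-5,7,4'-tris(methoxymethoxy)-6-prenyl-3'-geranylflavan-4-one propane-1,3-diyl dithioketal | CC(C)=CCC/C(C)=C/Cc1cc([C@@H]2CC4(SCCCS4)c3c(cc(OCOC)c(CC=C(C)C)c3OCOC)O2)ccc1OCOC | intermediate
23 | (2S)-5,7,4'-tris(methoxymethoxy)-6-prenyl-3'-geranylflavanone | CC(C)=CCC/C(C)=C/Cc1cc([C@@H]2CC(=O)c3c(cc(OCOC)c(CC=C(C)C)c3OCOC)O2)ccc1OCOC | intermediate
24 | (2S)-5,7,4'-trihydroxy-6-prenyl-3'-geranylflavanone | CC(C)=CCC/C(C)=C/Cc1cc([C@@H]2CC(=O)c3c(cc(O)c(CC=C(C)C)c3O)O2)ccc1O | target

## Step count and risks

Total: 14 steps. Longest linear sequence: 10 steps (steps 1–6 and 11–14); the ring B branch is steps 7–10.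

Step 12 (key step). Most likely failure: partial ionisation of the oxyphosphonium ion of 21 to a para-alkoxybenzylic cation before the phenoxide attacks, which erodes the configuration at C2 without changing the constitution; elimination to the styrene is the second escape. Fallback, setting out from 9 and coming back at 22: coupling and ring closure are run with a ring B that carries bromine in place of the geranyl chain, because a meta bromine destabilises the benzylic cation, and the chain is attached afterwards. Commercial 3-bromo-4-hydroxybenzaldehyde is protected (MOMCl, i-Pr2NEt) to 3-bromo-4-(methoxymethoxy)benzaldehyde F1. Sulfonium ylide methylenation (trimethylsulfonium iodide, KOH, MeCN; Corey–Chaykovsky) gives racemic 2-[3-bromo-4-(methoxymethoxy)phenyl]oxirane F2. Hydrolytic kinetic resolution with (S,S)-(salen)Co(OAc) (trivalent cobalt) and 0.55 equiv of water, which should consume the R enantiomer, leaves (2S)-2-[3-bromo-4-(methoxymethoxy)phenyl]oxirane F3. Dilithio species 20 opens F3 to the (1R)-bromo carbinol F4, and Mitsunobu closure as in step 12 gives the (2S)-3'-bromo chroman dithioketal F5. Bromine–lithium exchange (n-BuLi, THF, −78 °C) gives the 3'-lithio chroman dithioketal F6, and copper-catalysed allylation with 12 gives 22.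

Step 11. Most likely failure: incomplete C-lithiation beside the lithium phenoxide, or slow opening of 19 by the hindered dianion, during which lithium salts isomerise the electron-rich oxirane to an arylacetaldehyde. Fallback, from 9 back to 21: the phenol is masked with allyl bromide and K2CO3 in acetone to give 2-[2-(allyloxy)-4,6-bis(methoxymethoxy)-5-(3-methylbut-2-en-1-yl)phenyl]-1,3-dithiane F7. One equivalent of n-BuLi gives its 2-lithio derivative F8, which opens 19 to the O-allyl (1R)-carbinol F9. Pd(PPh3)4 (zerovalent palladium) with morpholine removes the allyl group to give 21. A silyl ether is avoided here because a neighbouring lithiated dithiane would invite oxygen-to-carbon silyl migration.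

Step 6. Most likely failure: loss of a MOM ether, since a Lewis acid with a thiol is also a standard way to cleave such acetals. Fallback, from 7 back to 9: aldehyde 8 is bypassed and the intact dithiane ring is introduced by electrophilic aromatic substitution of 7 with 1,3-dithian-2-ylium tetrafluoroborate in CH2Cl2 at low temperature with 2,6-di-tert-butylpyridine as acid scavenger. Both free positions of 7 are equivalent and ortho to the hydroxyl. This fallback makes no new intermediate (F0).

Step 10. Most likely failure: displacement of the α-chloride by formate or premature, uncontrolled ring closure under the amine–formate conditions, and acid-induced opening of the sensitive oxirane during isolation. Fallback, from 17 back to 19: NaBH4 in MeOH reduces 17 to the racemic chlorohydrin F10, NaOH closes it to the racemic oxirane F11, and hydrolytic kinetic resolution with (S,S)-(salen)Co(OAc) and 0.55 equiv of water removes the R enantiomer as its diol and leaves 19.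

Step 14. Most likely failure: acid-promoted addition of the freed phenols to the neighbouring prenyl and geranyl double bonds (chroman formation), and slow ring–chain equilibration of the 5-hydroxyflavanone that lowers the optical purity. Fallback, from 22 back to 24: the order is reversed and the cleavage mechanism changed. 22 is treated with TMSOTf and 2,2'-bipyridyl in MeCN to exchange the three aryl MOM ethers for silyl ethers, giving the tris(trimethylsilyl) ether dithioketal F12. Water hydrolyses this to the (2S)-5,7,4'-trihydroxy dithioketal F13, and only then is C4 unmasked with MeI and CaCO3 in aqueous MeCN. No protic acid meets the alkenes, and no carbonyl is present while the acetals are cleaved.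

## Further compounds

F1 | step 12 | 3-bromo-4-(methoxymethoxy)benzaldehyde | COCOc1ccc(C=O)cc1Br
F2 | step 12 | racemic 2-[3-bromo-4-(methoxymethoxy)phenyl]oxirane | COCOc1ccc(C2CO2)cc1Br
F3 | step 12 | (2S)-2-[3-bromo-4-(methoxymethoxy)phenyl]oxirane | COCOc1ccc([C@H]2CO2)cc1Br
F4 | step 12 | (1R)-1-[3-bromo-4-(methoxymethoxy)phenyl]-2-{2-[2-hydroxy-4,6-bis(methoxymethoxy)-5-(3-methylbut-2-en-1-yl)phenyl]-1,3-dithian-2-yl}ethanol | COCOc1ccc([C@H](O)CC4(SCCCS4)c2c(O)cc(OCOC)c(CC=C(C)C)c2OCOC)cc1Br
F5 | step 12 | (2S)-3'-bromo-5,7,4'-tris(methoxymethoxy)-6-prenylflavan-4-one propane-1,3-diyl dithioketal | COCOc1ccc([C@@H]2CC4(SCCCS4)c3c(cc(OCOC)c(CC=C(C)C)c3OCOC)O2)cc1Br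
F6 | step 12 | (2S)-3'-lithio-5,7,4'-tris(methoxymethoxy)-6-prenylflavan-4-one propane-1,3-diyl dithioketal | COCOc1ccc([C@@H]2CC4(SCCCS4)c3c(cc(OCOC)c(CC=C(C)C)c3OCOC)O2)cc1[Li]
F7 | step 11 | 2-[2-(allyloxy)-4,6-bis(methoxymethoxy)-5-(3-methylbut-2-en-1-yl)phenyl]-1,3-dithiane | C=CCOc1cc(OCOC)c(CC=C(C)C)c(OCOC)c1C1SCCCS1
F8 | step 11 | 2-lithio-2-[2-(allyloxy)-4,6-bis(methoxymethoxy)-5-(3-methylbut-2-en-1-yl)phenyl]-1,3-dithiane | C=CCOc1cc(OCOC)c(CC=C(C)C)c(OCOC)c1C1([Li])SCCCS1
F9 | step 11 | (1R)-2-{2-[2-(allyloxy)-4,6-bis(methoxymethoxy)-5-(3-methylbut-2-en-1-yl)phenyl]-1,3-dithian-2-yl}-1-{3-[(2E)-3,7-dimethylocta-2,6-dien-1-yl]-4-(methoxymethoxy)phenyl}ethanol | CC(C)=CCC/C(C)=C/Cc1cc([C@H](O)CC4(SCCCS4)c2c(OCC=C)cc(OCOC)c(CC=C(C)C)c2OCOC)ccc1OCOC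
F0 | step 6 | none | none
F10 | step 10 | racemic 2-chloro-1-{3-[(2E)-3,7-dimethylocta-2,6-dien-1-yl]-4-(methoxymethoxy)phenyl}ethanol | CC(C)=CCC/C(C)=C/Cc1cc(C(O)CCl)ccc1OCOC
F11 | step 10 | racemic 2-{3-[(2E)-3,7-dimethylocta-2,6-dien-1-yl]-4-(methoxymethoxy)phenyl}oxirane | CC(C)=CCC/C(C)=C/Cc1cc(C2CO2)ccc1OCOC
F12 | step 14 | (2S)-5,7,4'-tris(trimethylsilyloxy)-6-prenyl-3'-geranylflavan-4-one propane-1,3-diyl dithioketal | CC(C)=CCC/C(C)=C/Cc1cc([C@@H]2CC4(SCCCS4)c3c(cc(O[Si](C)(C)C)c(CC=C(C)C)c3O[Si](C)(C)C)O2)ccc1O[Si](C)(C)C
F13 | step 14 | (2S)-5,7,4'-trihydroxy-6-prenyl-3'-geranylflavan-4-one propane-1,3-diyl dithioketal | CC(C)=CCC/C(C)=C/Cc1cc([C@@H]2CC4(SCCCS4)c3c(cc(O)c(CC=C(C)C)c3O)O2)ccc1O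
A1 | alternative 1 | (2S)-5-hydroxy-7-(triisopropylsilyloxy)-4'-(tert-butyldimethylsilyloxy)-6-prenyl-3'-geranylflavanone | CC(C)=CCC/C(C)=C/Cc1cc([C@@H]2CC(=O)c3c(cc(O[Si](C(C)C)(C(C)C)C(C)C)c(CC=C(C)C)c3O)O2)ccc1O[Si](C)(C)C(C)(C)C
A2 | alternative 1 | (2S)-6-(diazoacetyl)-2-{4-(tert-butyldimethylsilyloxy)-3-[(2E)-3,7-dimethylocta-2,6-dien-1-yl]phenyl}-2,3-dihydro-4H-pyran-4-one | CC(C)=CCC/C(C)=C/Cc1cc([C@@H]2CC(=O)C=C(C(=O)C=[N+]=[N-])O2)ccc1O[Si](C)(C)C(C)(C)C
A3 | alternative 1 | triisopropyl[(5-methylhex-4-en-1-yn-1-yl)oxy]silane | CC(C)=CCC#CO[Si](C(C)C)(C(C)C)C(C)C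
A4 | alternative 2 | (2S)-4'-acetoxy-5,7-bis(methoxymethoxy)-6-prenyl-3'-geranylflavanone | CC(C)=CCC/C(C)=C/Cc1cc([C@@H]2CC(=O)c3c(cc(OCOC)c(CC=C(C)C)c3OCOC)O2)ccc1OC(C)=O
A5 | alternative 2 | (3S)-3-{4-acetoxy-3-[(2E)-3,7-dimethylocta-2,6-dien-1-yl]phenyl}-3-[3,5-bis(methoxymethoxy)-4-(3-methylbut-2-en-1-yl)phenoxy]propanoic acid | CC(C)=CCC/C(C)=C/Cc1cc([C@H](CC(=O)O)Oc2cc(OCOC)c(CC=C(C)C)c(OCOC)c2)ccc1OC(C)=O
A6 | alternative 3 | (2S,4RS)-5,7,4'-tris(methoxymethoxy)-6-prenyl-3'-geranylflavan-4-ol | CC(C)=CCC/C(C)=C/Cc1cc([C@@H]2CC(O)c3c(cc(OCOC)c(CC=C(C)C)c3OCOC)O2)ccc1OCOC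
A7 | alternative 3 | (1S,3RS)-3-[2-bromo-4,6-bis(methoxymethoxy)-5-(3-methylbut-2-en-1-yl)phenyl]-1-{3-[(2E)-3,7-dimethylocta-2,6-dien-1-yl]-4-(methoxymethoxy)phenyl}propane-1,3-diol | CC(C)=CCC/C(C)=C/Cc1cc([C@@H](O)CC(O)c2c(Br)cc(OCOC)c(CC=C(C)C)c2OCOC)ccc1OCOC
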